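The ring (numbered as 7-oxabicyclo[4.1.0]heptane: C1/C6 epoxide carbons, C3 side-chain carbon) is built from two three-carbon units in one flask. C3–C4–C5, with the first side-chain carbon, is dimethyl (S)-malate; C2–C1–C6 with its methyl is (Z)-1-bromo-3-iodobut-2-ene. Fráter–Seebach alkylation forms C2–C3; iodine–magnesium exchange and cycloacylation of the malate C1 ester then form C5–C6, giving a hydroxy enone ester. The step exploits the match of the contiguous C3(carbon)–C4(O)–C5(O) array with malic acid and of the epoxide carbons with a (Z)-trisubstituted alkene. Reduction, directed epoxidation, side-chain coupling, angeloylation and a last epoxidation follow.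

Key step: step 3

Assumption: i-PrBu2MgLi is used as a stock solution prepared beforehand from i-PrMgBr and two equivalents of BuLi, and (2Z)-2-methylbut-2-enoic anhydride (angelic anhydride) is taken as a purchasable reagent.

Step 1
Reactants: 1 but-2-yn-1-ol
Product: 2 (2Z)-3-iodobut-2-en-1-ol
Conditions: NaAlH2(OCH2CH2OMe)2, THF, 0 °C to rt; then I2, −78 to 0 °C
Reagents that add atoms: iodine, II
Why: Hydroxyl-directed trans-hydroalumination of the propargylic alcohol puts aluminium on C3, and iodinolysis with retention should give the (Z)-iodoalkene (directed hydroalumination–iodination).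

Step 2
Reactants: 2 (2Z)-3-iodobut-2-en-1-ol
Product: 3 (2Z)-1-bromo-3-iodobut-2-ene
Conditions: CBr4, PPh3, CH2Cl2, 0 °C
Reagents that add atoms: tetrabromomethane, BrC(Br)(Br)Br
Why: The Appel reaction converts the primary allylic alcohol into the bromide without touching the alkenyl iodide or its geometry.

Step 3
Reactants: 4 dimethyl (2S)-2-hydroxybutanedioate (dimethyl (S)-malate); 3 (2Z)-1-bromo-3-iodobut-2-ene
Product: 8 methyl (1S,6S)-6-hydroxy-4-methyl-5-oxocyclohex-3-ene-1-carboxylate, via alkylated malate 5 (not isolated), via dilithium enolate 6 (not isolated), via cyclised ester enolate 7 (not isolated)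
Conditions: LiN(i-Pr)2 (2.2 equiv), THF, −78 to −20 °C; 3, −78 to −10 °C; LiN(i-Pr)2 (1.2 equiv), −78 °C; i-PrBu2MgLi (1.1 equiv), −78 to −30 °C; AcOH, −78 °C
Reagents that add atoms: none
Why: The chelated dilithium alkoxide–enolate of 4 is C-alkylated at C3 by the allylic bromide (Fráter–Seebach alkylation, SN2), which forms ring bond C2–C3, and the second portion of lithium amide re-forms the chelated enolate, which masks the C4 ester and erases the C3 centre. Iodine–magnesium exchange with the triorganomagnesate should keep the (Z)-geometry, and the alkenylmagnesium then attacks the only free ester, C1 of the malate, in a 6-exo-trig acyl substitution that forms C5–C6 and the enone; the closest known type is the Parham cycloacylation. The carbinol centre comes unchanged from (S)-malate, because as an α-oxido carbon it is not deprotonated. The ester-bearing centre is set in the quench, where the exocyclic ester enolate should be protonated on the face opposite the pseudoaxial neighbouring C–O bond, as in the protonation of α-alkylated malate dianions, to give the cis hydroxy ester. The step needs chemoselectivity between the two esters, secured by the enolate mask, and a configurationally stable alkenyl metal, secured by exchange at −78 °C. Diisopropylamine is hindered and weakly acidic and should not quench the ate complex at this temperature, which is why a magnesate and not an alkyllithium is used.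

Step 4
Reactants: 8 methyl (1S,6S)-6-hydroxy-4-methyl-5-oxocyclohex-3-ene-1-carboxylate
Product: 9 methyl (1S,5R,6S)-5,6-dihydroxy-4-methylcyclohex-3-ene-1-carboxylate
Conditions: NaBH4, CeCl3·7H2O, MeOH, −78 °C
Reagents that add atoms: none
Why: Luche reduction gives 1,2-reduction of the enone, and hydride should add anti to the pseudoaxial C6–O bond (ester equatorial), so that the new carbinol is cis to both neighbours.

Step 5
Reactants: 9 methyl (1S,5R,6S)-5,6-dihydroxy-4-methylcyclohex-3-ene-1-carboxylate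
Product: 10 methyl (1R,3S,4S,5S,6S)-4,5-dihydroxy-6-methyl-7-oxabicyclo[4.1.0]heptane-3-carboxylate
Conditions: VO(acac)2 (5 mol %), t-BuOOH, CH2Cl2, 0 °C to rt
Reagents that add atoms: tert-butyl hydroperoxide, CC(C)(C)OO
Why: Vanadium-catalysed hydroxyl-directed epoxidation should deliver oxygen to the alkene face that carries the allylic hydroxyl, which sets both epoxide carbons cis to the diol.

Step 6
Reactants: 10 methyl (1R,3S,4S,5S,6S)-4,5-dihydroxy-6-methyl-7-oxabicyclo[4.1.0]heptane-3-carboxylate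
Product: 11 methyl (1R,3S,4S,5S,6R)-6-methyl-4,5-bis[(triethylsilyl)oxy]-7-oxabicyclo[4.1.0]heptane-3-carboxylate
Conditions: Et3SiCl, imidazole, DMAP (cat.), DMF, rt
Reagents that add atoms: chlorotriethylsilane, CC[Si](Cl)(CC)CC
Why: Silylation of both secondary alcohols under non-acidic conditions protects them against the strong bases of steps 7 and 8 and leaves the epoxide intact.

Step 7
Reactants: 11 methyl (1R,3S,4S,5S,6R)-6-methyl-4,5-bis[(triethylsilyl)oxy]-7-oxabicyclo[4.1.0]heptane-3-carboxylate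
Product: 13 1-[(1R,3S,4S,5S,6R)-6-methyl-4,5-bis[(triethylsilyl)oxy]-7-oxabicyclo[4.1.0]heptan-3-yl]ethan-1-one, via silyl ketone enolate 12 (not isolated)
Conditions: Me3SiCH2Li (2.5 equiv), pentane–THF, −78 to 0 °C; then MeOH, 0 °C
Reagents that add atoms: (trimethylsilyl)methyllithium, [Li]C[Si](C)(C)C
Why: Acyl substitution of the ester gives an α-silyl ketone that the second equivalent holds as its enolate, which stops over-addition, and methanolysis then cleaves the C–Si bond (one-flask conversion of an ester into a methyl ketone).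

Step 8
Reactants: 13 1-[(1R,3S,4S,5S,6R)-6-methyl-4,5-bis[(triethylsilyl)oxy]-7-oxabicyclo[4.1.0]heptan-3-yl]ethan-1-one
Product: 14 1-[(1R,3S,4S,5S,6R)-6-methyl-4,5-bis[(triethylsilyl)oxy]-7-oxabicyclo[4.1.0]heptan-3-yl]ethenyl trifluoromethanesulfonate
Conditions: KN(SiMe3)2, THF, −78 °C; then PhNTf2
Reagents that add atoms: N-phenylbis(trifluoromethanesulfonimide), O=S(=O)(N(c1ccccc1)S(=O)(=O)C(F)(F)F)C(F)(F)F
Why: Kinetic deprotonation on the methyl side and O-triflation give the 1,1-disubstituted alkenyl triflate, and because the enolate is formed away from the ring the C3 centre is not touched (enol triflate formation).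

Step 9
Reactants: 15 4-methylpent-3-en-1-ol
Product: 16 4-methylpent-3-enal
Conditions: Dess–Martin periodinane, NaHCO3, CH2Cl2, 0 °C; used at once
Reagents that add atoms: none
Why: Buffered Dess–Martin oxidation gives the β,γ-unsaturated aldehyde under conditions that should not move the double bond into conjugation.

Step 10
Reactants: 14 1-[(1R,3S,4S,5S,6R)-6-methyl-4,5-bis[(triethylsilyl)oxy]-7-oxabicyclo[4.1.0]heptan-3-yl]ethenyl trifluoromethanesulfonate; 16 4-methylpent-3-enal
Product: 17 (3S)-6-methyl-2-[(1R,3R,4S,5S,6R)-6-methyl-4,5-bis[(triethylsilyl)oxy]-7-oxabicyclo[4.1.0]heptan-3-yl]hepta-1,5-dien-3-ol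
Conditions: CrCl2 (4 equiv), NiCl2 (2 mol %), N-[2-(4-isopropyl-4,5-dihydro-1,3-oxazol-2-yl)-6-methylphenyl]methanesulfonamide (ligand enantiomer matched to the (S)-carbinol), Et3N, THF, rt
Reagents that add atoms: none
Why: Nozaki–Hiyama–Kishi coupling of the alkenyl triflate with the aldehyde forms the side-chain C–C bond and the 2-substituted allylic alcohol in one step, and the (S)-carbinol is to be set by the chiral sulfonamide ligand on chromium (reagent control).

Step 11
Reactants: 17 (3S)-6-methyl-2-[(1R,3R,4S,5S,6R)-6-methyl-4,5-bis[(triethylsilyl)oxy]-7-oxabicyclo[4.1.0]heptan-3-yl]hepta-1,5-dien-3-ol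
Product: 18 (1R,3R,4S,5S,6S)-3-[(3S)-3-hydroxy-6-methylhepta-1,5-dien-2-yl]-6-methyl-7-oxabicyclo[4.1.0]heptane-4,5-diol
Conditions: Bu4NF, THF, 0 °C
Reagents that add atoms: none
Why: Fluoride cleaves both triethylsilyl ethers, and the epoxy alcohol is safe because its hydroxyl is cis to the epoxide and cannot open it in a Payne rearrangement (desilylation).

Step 12
Reactants: 18 (1R,3R,4S,5S,6S)-3-[(3S)-3-hydroxy-6-methylhepta-1,5-dien-2-yl]-6-methyl-7-oxabicyclo[4.1.0]heptane-4,5-diol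
Product: 19 (3S)-6-methyl-2-[(1R,3R,4S,5S,6R)-6-methyl-4,5-bis{[(2Z)-2-methylbut-2-enoyl]oxy}-7-oxabicyclo[4.1.0]heptan-3-yl]hepta-1,5-dien-3-yl (2Z)-2-methylbut-2-enoate
Conditions: LiN(SiMe3)2 (3.5 equiv), angelic anhydride (4.5 equiv), THF, −78 to 0 °C
Reagents that add atoms: (2Z)-2-methylbut-2-enoic anhydride, C/C=C(/C)C(=O)OC(=O)/C(C)=C\C
Why: Acylation of the three lithium alkoxides by the anhydride at low temperature installs the angelates without the nucleophilic amine catalysis that isomerises angelate to tiglate (alkoxide acylation).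

Step 13
Reactants: 19 (3S)-6-methyl-2-[(1R,3R,4S,5S,6R)-6-methyl-4,5-bis{[(2Z)-2-methylbut-2-enoyl]oxy}-7-oxabicyclo[4.1.0]heptan-3-yl]hepta-1,5-dien-3-yl (2Z)-2-methylbut-2-enoate
Product: 20 (2S)-1-[(2R)-3,3-dimethyloxiran-2-yl]-3-[(1R,3R,4S,5S,6R)-6-methyl-4,5-bis{[(2Z)-2-methylbut-2-enoyl]oxy}-7-oxabicyclo[4.1.0]heptan-3-yl]but-3-en-2-yl (2Z)-2-methylbut-2-enoate (CNP0258231.4)
Conditions: 1,2:4,5-di-O-isopropylidene-β-D-erythro-hexo-2,3-diulo-2,6-pyranose (30 mol %), KHSO5 (as 2KHSO5·KHSO4·K2SO4), K2CO3, Bu4NHSO4, MeCN–dimethoxymethane–aqueous buffer (pH 10.5), 0 °C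
Reagents that add atoms: potassium peroxymonosulfate, [K+].OOS(=O)(=O)[O-]
Why: In the Shi epoxidation the chiral dioxirane should react with the electron-rich trisubstituted alkene in preference to the 1,1-disubstituted alkene and the electron-poor angelates, and the D-fructose-derived ketone should give the (R)-epoxide (catalyst control).

Compound list
1 | but-2-yn-1-ol | CC#CCO | starting material
2 | (2Z)-3-iodobut-2-en-1-ol | OC/C=C(/C)I | intermediate
3 | (2Z)-1-bromo-3-iodobut-2-ene | BrC/C=C(/C)I | intermediate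
4 | dimethyl (2S)-2-hydroxybutanedioate (dimethyl (S)-malate) | COC(=O)C[C@H](O)C(=O)OC | starting material
5 | dimethyl (2S,3R)-2-hydroxy-3-[(2Z)-3-iodobut-2-en-1-yl]butanedioate (present as its lithium alkoxide) | COC(=O)[C@@H](O)[C@@H](C/C=C(/C)I)C(=O)OC | intermediate
6 | dilithium alkoxide–ester enolate formed from 5 | COC(O[Li])=C(C/C=C(/C)I)[C@H](O[Li])C(=O)OC | intermediate
7 | lithium alkoxide–ester enolate of 8 | COC(O[Li])=C1CC=C(C)C(=O)[C@H]1O[Li] | intermediate
8 | methyl (1S,6S)-6-hydroxy-4-methyl-5-oxocyclohex-3-ene-1-carboxylate | COC(=O)[C@H]1CC=C(C)C(=O)[C@H]1O | intermediate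
9 | methyl (1S,5R,6S)-5,6-dihydroxy-4-methylcyclohex-3-ene-1-carboxylate | COC(=O)[C@H]1CC=C(C)[C@@H](O)[C@H]1O | intermediate
10 | methyl (1R,3S,4S,5S,6S)-4,5-dihydroxy-6-methyl-7-oxabicyclo[4.1.0]heptane-3-carboxylate | COC(=O)[C@H]1C[C@H]2O[C@@]2(C)[C@@H](O)[C@H]1O | intermediate
11 | methyl (1R,3S,4S,5S,6R)-6-methyl-4,5-bis[(triethylsilyl)oxy]-7-oxabicyclo[4.1.0]heptane-3-carboxylate | COC(=O)[C@H]1C[C@H]2O[C@@]2(C)[C@@H](O[Si](CC)(CC)CC)[C@H]1O[Si](CC)(CC)CC | intermediate
12 | lithium enolate of 1-[(1R,3S,4S,5S,6R)-6-methyl-4,5-bis[(triethylsilyl)oxy]-7-oxabicyclo[4.1.0]heptan-3-yl]-2-(trimethylsilyl)ethan-1-one | C[Si](C)(C)C=C(O[Li])[C@H]1C[C@H]2O[C@@]2(C)[C@@H](O[Si](CC)(CC)CC)[C@H]1O[Si](CC)(CC)CC | intermediate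
13 | 1-[(1R,3S,4S,5S,6R)-6-methyl-4,5-bis[(triethylsilyl)oxy]-7-oxabicyclo[4.1.0]heptan-3-yl]ethan-1-one | CC(=O)[C@H]1C[C@H]2O[C@@]2(C)[C@@H](O[Si](CC)(CC)CC)[C@H]1O[Si](CC)(CC)CC | intermediate
14 | 1-[(1R,3S,4S,5S,6R)-6-methyl-4,5-bis[(triethylsilyl)oxy]-7-oxabicyclo[4.1.0]heptan-3-yl]ethenyl trifluoromethanesulfonate | C=C(OS(=O)(=O)C(F)(F)F)[C@H]1C[C@H]2O[C@@]2(C)[C@@H](O[Si](CC)(CC)CC)[C@H]1O[Si](CC)(CC)CC | intermediate
15 | 4-methylpent-3-en-1-ol | CC(C)=CCCO | starting material
16 | 4-methylpent-3-enal | CC(C)=CCC=O | intermediate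
17 | (3S)-6-methyl-2-[(1R,3R,4S,5S,6R)-6-methyl-4,5-bis[(triethylsilyl)oxy]-7-oxabicyclo[4.1.0]heptan-3-yl]hepta-1,5-dien-3-ol | C=C([C@@H](O)CC=C(C)C)[C@H]1C[C@H]2O[C@@]2(C)[C@@H](O[Si](CC)(CC)CC)[C@H]1O[Si](CC)(CC)CC | intermediate
18 | (1R,3R,4S,5S,6S)-3-[(3S)-3-hydroxy-6-methylhepta-1,5-dien-2-yl]-6-methyl-7-oxabicyclo[4.1.0]heptane-4,5-diol | C=C([C@@H](O)CC=C(C)C)[C@H]1C[C@H]2O[C@@]2(C)[C@@H](O)[C@H]1O | intermediate
19 | (3S)-6-methyl-2-[(1R,3R,4S,5S,6R)-6-methyl-4,5-bis{[(2Z)-2-methylbut-2-enoyl]oxy}-7-oxabicyclo[4.1.0]heptan-3-yl]hepta-1,5-dien-3-yl (2Z)-2-methylbut-2-enoate | C=C([C@H](CC=C(C)C)OC(=O)/C(C)=C\C)[C@H]1C[C@H]2O[C@@]2(C)[C@@H](OC(=O)/C(C)=C\C)[C@H]1OC(=O)/C(C)=C\C | intermediate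
20 | (2S)-1-[(2R)-3,3-dimethyloxiran-2-yl]-3-[(1R,3R,4S,5S,6R)-6-methyl-4,5-bis{[(2Z)-2-methylbut-2-enoyl]oxy}-7-oxabicyclo[4.1.0]heptan-3-yl]but-3-en-2-yl (2Z)-2-methylbut-2-enoate | C=C([C@H](C[C@H]1OC1(C)C)OC(=O)/C(C)=C\C)[C@H]1C[C@H]2O[C@@]2(C)[C@@H](OC(=O)/C(C)=C\C)[C@H]1OC(=O)/C(C)=C\C | target

Total step count: 13. Longest linear sequence: 12 steps (steps 1–8 and 10–13; step 9 is a one-step side branch).

Steps most likely to fail

Step 3. Three things may go wrong. Re-enolisation may be incomplete before the exchange, so that the alkenylmagnesium acylates the wrong ester. A proton may be transferred to the alkenyl metal before ring closure. The final protonation may show poor facial selectivity at the ester-bearing centre. The fallback sets out from 4 and 3 and comes back at 8, and makes the two ring bonds in separate, precedented steps. Fráter–Seebach alkylation gives 5, now isolated. Deprotonation with LiN(i-Pr)2 (2.2 equiv) and protonation with AcOH at −78 °C give dimethyl (2S,3S)-2-hydroxy-3-[(2Z)-3-iodobut-2-en-1-yl]butanedioate F1. Chemoselective reduction of the α-hydroxy ester (BH3·SMe2, NaBH4 cat., THF) gives methyl (2S,3S)-3,4-dihydroxy-2-[(2Z)-3-iodobut-2-en-1-yl]butanoate F2. Oxidation of the primary alcohol (TEMPO cat., PhI(OAc)2, CH2Cl2) gives methyl (2S,3S)-3-hydroxy-2-[(2Z)-3-iodobut-2-en-1-yl]-4-oxobutanoate F3. Intramolecular Nozaki–Hiyama–Kishi reaction (CrCl2, NiCl2 cat., DMF, high dilution) closes C5–C6 to 9 together with methyl (1S,5S,6S)-5,6-dihydroxy-4-methylcyclohex-3-ene-1-carboxylate F4. Oxidation of the mixture with MnO2 converges on 8, which re-enters at step 4.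

Step 10. The facial selectivity at the new carbinol may be poor if the ligand control is opposed by the neighbouring ring centre. The fallback sets out from 14 and 16 and comes back at 17. Coupling without the chiral ligand (CrCl2, NiCl2 cat., DMF) gives 17 mixed with (3R)-6-methyl-2-[(1R,3R,4S,5S,6R)-6-methyl-4,5-bis[(triethylsilyl)oxy]-7-oxabicyclo[4.1.0]heptan-3-yl]hepta-1,5-dien-3-ol F5. Buffered Dess–Martin oxidation of the mixture gives 6-methyl-2-[(1R,3R,4S,5S,6R)-6-methyl-4,5-bis[(triethylsilyl)oxy]-7-oxabicyclo[4.1.0]heptan-3-yl]hepta-1,5-dien-3-one F6. Corey–Bakshi–Shibata reduction with the (R)-methyl oxazaborolidine and BH3·SMe2 at −30 °C returns 17.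

Step 12. Angelate may isomerise to tiglate during acylation, and acylation of the hindered axial C4 hydroxyl may stay incomplete. The fallback sets out from 18 and comes back at 19, and builds the (Z)-alkenes after the ester bonds are in place. Esterification with 2-[bis(2,2,2-trifluoroethoxy)phosphoryl]propanoic acid (DCC, DMAP cat., CH2Cl2) gives (3S)-6-methyl-2-[(1R,3R,4S,5S,6R)-6-methyl-4,5-bis({2-[bis(2,2,2-trifluoroethoxy)phosphoryl]propanoyl}oxy)-7-oxabicyclo[4.1.0]heptan-3-yl]hepta-1,5-dien-3-yl 2-[bis(2,2,2-trifluoroethoxy)phosphoryl]propanoate F7. Threefold Still–Gennari olefination with acetaldehyde (KN(SiMe3)2, 18-crown-6, THF, −78 °C) then gives 19.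

Further compounds
F1 | step 3 | dimethyl (2S,3S)-2-hydroxy-3-[(2Z)-3-iodobut-2-en-1-yl]butanedioate | COC(=O)[C@@H](O)[C@H](C/C=C(/C)I)C(=O)OC
F2 | step 3 | methyl (2S,3S)-3,4-dihydroxy-2-[(2Z)-3-iodobut-2-en-1-yl]butanoate | OC[C@@H](O)[C@H](C/C=C(/C)I)C(=O)OC
F3 | step 3 | methyl (2S,3S)-3-hydroxy-2-[(2Z)-3-iodobut-2-en-1-yl]-4-oxobutanoate | O=C[C@@H](O)[C@H](C/C=C(/C)I)C(=O)OC
F4 | step 3 | methyl (1S,5S,6S)-5,6-dihydroxy-4-methylcyclohex-3-ene-1-carboxylate | COC(=O)[C@H]1CC=C(C)[C@H](O)[C@H]1O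
F5 | step 10 | (3R)-6-methyl-2-[(1R,3R,4S,5S,6R)-6-methyl-4,5-bis[(triethylsilyl)oxy]-7-oxabicyclo[4.1.0]heptan-3-yl]hepta-1,5-dien-3-ol | C=C([C@H](O)CC=C(C)C)[C@H]1C[C@H]2O[C@@]2(C)[C@@H](O[Si](CC)(CC)CC)[C@H]1O[Si](CC)(CC)CC
F6 | step 10 | 6-methyl-2-[(1R,3R,4S,5S,6R)-6-methyl-4,5-bis[(triethylsilyl)oxy]-7-oxabicyclo[4.1.0]heptan-3-yl]hepta-1,5-dien-3-one | C=C(C(=O)CC=C(C)C)[C@H]1C[C@H]2O[C@@]2(C)[C@@H](O[Si](CC)(CC)CC)[C@H]1O[Si](CC)(CC)CC
F7 | step 12 | (3S)-6-methyl-2-[(1R,3R,4S,5S,6R)-6-methyl-4,5-bis({2-[bis(2,2,2-trifluoroethoxy)phosphoryl]propanoyl}oxy)-7-oxabicyclo[4.1.0]heptan-3-yl]hepta-1,5-dien-3-yl 2-[bis(2,2,2-trifluoroethoxy)phosphoryl]propanoate | C=C([C@H](CC=C(C)C)OC(=O)C(C)P(=O)(OCC(F)(F)F)OCC(F)(F)F)[C@H]1C[C@H]2O[C@@]2(C)[C@@H](OC(=O)C(C)P(=O)(OCC(F)(F)F)OCC(F)(F)F)[C@H]1OC(=O)C(C)P(=O)(OCC(F)(F)F)OCC(F)(F)F
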